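**Assumption:** the target SMILES has no stereocentres (the molecule is achiral), so "single enantiomer" needs no stereocontrol. The only stereo-element in the route is the E-alkene of chalcone 9, which is consumed in the next step. The route is a paper proposal built on classical flavone chemistry and has not been run.

## Retrosynthetic overview

1. Target ⇒ hydrogenolysis of a 7-O-benzyl ether, preceded by selective acylation of the free 8-OH of a 5,8-dihydroxy-7-benzyloxyflavone (the 5-OH is chelated to C4=O and unreactive).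
2. The 8-OH comes from Elbs persulfate oxidation para to the 5-OH of 7-benzyloxy-5-hydroxy-3,6,4'-trimethoxyflavone.
3. That flavone comes from a 5,7-dibenzyloxy-3-methoxyflavone by chelation-controlled 5-O-debenzylation; the pyranone C ring and 3-oxygen come from an Algar–Flynn–Oyamada (AFO) cyclisation of a 2'-hydroxychalcone, then 3-O-methylation.
4. The chalcone comes from Claisen–Schmidt condensation of p-anisaldehyde with 2-hydroxy-4,6-dibenzyloxy-5-methoxyacetophenone.
5. That A-ring ketone comes from phloroacetophenone by dibenzylation, Elbs oxidation and O-methylation. Ring order: A ring bought, B ring bought, C ring formed in the AFO step.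

## Route

**Step 1**
Reactants: 1 (2',4',6'-trihydroxyacetophenone); 2 (benzyl bromide)
Product: 3, 1-[2,4-bis(benzyloxy)-6-hydroxyphenyl]ethan-1-one
Conditions: BnBr (2.1 equiv), K2CO3, DMF, rt → 60 °C
Reagents that add atoms: benzyl bromide, BrCc1ccccc1
Why: Williamson etherification; one ortho OH stays free because it is hydrogen-bonded to the ketone and is the least nucleophilic. (3 is also a catalogue compound; buying it removes this step.)

**Step 2**
Reactants: 3; 4 (potassium persulfate)
Product: 5, 1-[2,4-bis(benzyloxy)-3,6-dihydroxyphenyl]ethan-1-one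
Conditions: K2S2O8, aq NaOH/pyridine, 0–20 °C, 24 h; then 2 M HCl, Na2SO3, toluene, 80 °C
Reagents that add atoms: potassium persulfate, [K+].[K+].[O-]S(=O)(=O)OOS(=O)(=O)[O-]
Why: Elbs persulfate oxidation; the phenolate attacks the peroxide O through the carbon para to the free OH, giving an aryl sulfate that is hydrolysed to the quinol.

**Step 3**
Reactants: 5; 6 (iodomethane)
Product: 7, 1-[2,4-bis(benzyloxy)-6-hydroxy-3-methoxyphenyl]ethan-1-one
Conditions: MeI (1.1 equiv), K2CO3, acetone, reflux, N2
Reagents that add atoms: iodomethane, CI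
Why: Selective Williamson methylation of the new non-chelated OH; the ortho-carbonyl OH is chelated and stays free with one equivalent of MeI.

**Step 4**
Reactants: 7; 8 (4-methoxybenzaldehyde)
Product: 9, (E)-1-[2,4-bis(benzyloxy)-6-hydroxy-3-methoxyphenyl]-3-(4-methoxyphenyl)prop-2-en-1-one
Conditions: 50% aq KOH, EtOH–THF, rt, 24–48 h
Reagents that add atoms: 4-methoxybenzaldehyde, COc1ccc(C=O)cc1
Why: Claisen–Schmidt aldol condensation; E1cB dehydration gives the E-chalcone, and the aldehyde cannot enolise.

**Step 5**
Reactants: 9; 10 (hydrogen peroxide)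
Product: 11, 5,7-bis(benzyloxy)-3-hydroxy-6-methoxy-2-(4-methoxyphenyl)-4H-chromen-4-one
Conditions: 30% H2O2, 2 M NaOH, MeOH–THF, 0 °C → rt
Reagents that add atoms: hydrogen peroxide, OO
Why: Algar–Flynn–Oyamada oxidative cyclisation; the 4-methoxyphenyl group favours 6-endo closure at the β-carbon (flavonol) over aurone formation.

**Step 6**
Reactants: 11; 6 (iodomethane)
Product: 12, 5,7-bis(benzyloxy)-3,6-dimethoxy-2-(4-methoxyphenyl)-4H-chromen-4-one
Conditions: MeI, K2CO3, acetone, reflux
Reagents that add atoms: iodomethane, CI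
Why: Williamson methylation of the only free OH (3-OH).

**Step 7**
Reactants: 12
Product: 13, 7-(benzyloxy)-5-hydroxy-3,6-dimethoxy-2-(4-methoxyphenyl)-4H-chromen-4-one
Conditions: MgBr2·OEt2 (3 equiv), toluene–Et2O, 80 °C; dil. HCl work-up
Reagents that add atoms: none
Why: Chelation-controlled Lewis-acid debenzylation; Mg bridges C4=O and the peri 5-O, so only that benzyl ether is cleaved, and the 7-OBn and methyl ethers survive.

**Step 8**
Reactants: 13; 4 (potassium persulfate)
Product: 14, 7-(benzyloxy)-5,8-dihydroxy-3,6-dimethoxy-2-(4-methoxyphenyl)-4H-chromen-4-one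
Conditions: K2S2O8, aq KOH/pyridine, 15–20 °C, 24 h; acidify and recover unreacted 13; then HCl, Na2SO3, 80 °C, 30 min; handle under N2
Reagents that add atoms: potassium persulfate, [K+].[K+].[O-]S(=O)(=O)OOS(=O)(=O)[O-]
Why: Elbs persulfate oxidation; C8 is para to the 5-OH and is the only unsubstituted A-ring carbon, so the regiochemistry is unambiguous.

**Step 9**
Reactants: 14; 15 (3-methylbutanoyl chloride, isovaleryl chloride)
Product: 16, 7-(benzyloxy)-5-hydroxy-3,6-dimethoxy-2-(4-methoxyphenyl)-4-oxo-4H-chromen-8-yl 3-methylbutanoate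
Conditions: isovaleryl chloride (1.05 equiv), Et3N, CH2Cl2, −20 → 0 °C, Ar
Reagents that add atoms: isovaleryl chloride, CC(C)CC(=O)Cl
Why: Selective O-acylation; the 8-OH is a free phenol while the 5-OH is deactivated by chelation to C4=O, and the 7-O is blocked as its benzyl ether.

**Step 10**
Reactants: 16
Product: 17, 5,7-dihydroxy-3,6-dimethoxy-2-(4-methoxyphenyl)-4-oxo-4H-chromen-8-yl 3-methylbutanoate (target)
Conditions: H2 (1 atm), 10% Pd/C, EtOAc, rt, 1–3 h; filter and concentrate without base
Reagents that add atoms: none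
Why: Catalytic hydrogenolysis of the benzyl ether; the neutral, aprotic conditions leave the ester and the flavone C2=C3 intact and avoid 8→7 acyl migration.

## Compound list

1 | 2',4',6'-trihydroxyacetophenone | CC(=O)c1c(O)cc(O)cc1O | starting material
2 | benzyl bromide | BrCc1ccccc1 | starting material
3 | 1-[2,4-bis(benzyloxy)-6-hydroxyphenyl]ethan-1-one | CC(=O)c1c(O)cc(OCc2ccccc2)cc1OCc3ccccc3 | intermediate
4 | potassium persulfate | [K+].[K+].[O-]S(=O)(=O)OOS(=O)(=O)[O-] | starting material (reagent)
5 | 1-[2,4-bis(benzyloxy)-3,6-dihydroxyphenyl]ethan-1-one | CC(=O)c1c(O)cc(OCc2ccccc2)c(O)c1OCc3ccccc3 | intermediate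
6 | iodomethane | CI | starting material (reagent)
7 | 1-[2,4-bis(benzyloxy)-6-hydroxy-3-methoxyphenyl]ethan-1-one | CC(=O)c1c(O)cc(OCc2ccccc2)c(OC)c1OCc3ccccc3 | intermediate
8 | 4-methoxybenzaldehyde | COc1ccc(C=O)cc1 | starting material
9 | (E)-1-[2,4-bis(benzyloxy)-6-hydroxy-3-methoxyphenyl]-3-(4-methoxyphenyl)prop-2-en-1-one | COc1ccc(/C=C/C(=O)c2c(O)cc(OCc3ccccc3)c(OC)c2OCc4ccccc4)cc1 | intermediate
10 | hydrogen peroxide | OO | starting material (reagent)
11 | 5,7-bis(benzyloxy)-3-hydroxy-6-methoxy-2-(4-methoxyphenyl)-4H-chromen-4-one | COc1ccc(-c2oc3cc(OCc4ccccc4)c(OC)c(OCc5ccccc5)c3c(=O)c2O)cc1 | intermediate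
12 | 5,7-bis(benzyloxy)-3,6-dimethoxy-2-(4-methoxyphenyl)-4H-chromen-4-one | COc1ccc(-c2oc3cc(OCc4ccccc4)c(OC)c(OCc5ccccc5)c3c(=O)c2OC)cc1 | intermediate
13 | 7-(benzyloxy)-5-hydroxy-3,6-dimethoxy-2-(4-methoxyphenyl)-4H-chromen-4-one | COc1ccc(-c2oc3cc(OCc4ccccc4)c(OC)c(O)c3c(=O)c2OC)cc1 | intermediate
14 | 7-(benzyloxy)-5,8-dihydroxy-3,6-dimethoxy-2-(4-methoxyphenyl)-4H-chromen-4-one | COc1ccc(-c2oc3c(O)c(OCc4ccccc4)c(OC)c(O)c3c(=O)c2OC)cc1 | intermediate
15 | 3-methylbutanoyl chloride (isovaleryl chloride) | CC(C)CC(=O)Cl | starting material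
16 | 7-(benzyloxy)-5-hydroxy-3,6-dimethoxy-2-(4-methoxyphenyl)-4-oxo-4H-chromen-8-yl 3-methylbutanoate | COc1ccc(-c2oc3c(OC(=O)CC(C)C)c(OCc4ccccc4)c(OC)c(O)c3c(=O)c2OC)cc1 | intermediate
17 | 5,7,8-trihydroxy-3,6,4'-trimethoxyflavone 8-isovalerate | COc1ccc(-c2oc3c(OC(=O)CC(C)C)c(O)c(OC)c(O)c3c(=O)c2OC)cc1 | target

## Summary

Total steps: 10 (9 if 3 is purchased).
Longest linear sequence: 10 steps, fully linear from 1.

Three steps most likely to fail, each with a fallback that changes the approach:

1. **Step 8 (Elbs oxidation of flavone 13).** Risks are low conversion and over-oxidation of the quinol to the 5,8-quinone. Fallback: iodinate C8 of 13 with NIS (the only free A-ring position), then Miyaura borylation and oxidation of the boronate (NaBO3 or H2O2) to give 14. An alternative is C8 formylation followed by Dakin oxidation, which works because the aldehyde is para to the 5-OH.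
2. **Step 2 (Elbs oxidation of the poorly water-soluble, hindered acetophenone 3).** Fallback: avoid C–H oxidation by starting from methyl 3,5-dihydroxy-4-methoxybenzoate. Dibenzylate, convert the ester to the aldehyde, run a Baeyer–Villiger/Dakin oxidation to the symmetric 3,5-bis(benzyloxy)-4-methoxyphenol, then ortho-acetylate (Fries or Friedel–Crafts) to reach 7 with no regiochemical ambiguity.
3. **Step 5 (AFO cyclisation).** A 6'-alkoxy chalcone can divert to the aurone. Fallback: drop the chalcone route and use a Baker–Venkataraman sequence on the ω-methoxy ketone. Make it by Hoesch acylation of phloroglucinol with methoxyacetonitrile, then apply the same benzylation, Elbs and methylation steps. O-Anisoylation, KOH/pyridine acyl migration to the α-methoxy-1,3-diketone and acid cyclodehydration then give 3-methoxyflavone 12 (or 13) directly, with the 3-OMe already in place.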